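**Retrosynthetic overview**
1. Feature: C3 and C4 of ring A form a 3-oxygenated 2-methyl-2-(oxymethyl)cyclohexanone whose carbonyl carbon is C5; C4 is quaternary, so C10 is the only enolisable carbon and ring B can be annulated across C10 and C5.
2. Side chain last: the 2-substituted 1,3-diene comes from ethylene enyne metathesis of a C13≡C14 alkyne; the alkyne comes from a δ-lactol; the δ-lactone comes from iodolactonisation of a C13 acid onto C7=C8, which places the C8 oxygen cis to the C9 chain.
3. The C9 chain (C11–C13) comes from cuprate 1,4-addition anti to C20 onto an 8-methyl-8-en-7-one, with the enolate trapped as triflate (then 7-ene); that enone comes from the annulation product by C8 methylation, Li/NH3 (C5–H) and dehydrogenation.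
4. Ring B (second ring) comes from Robinson annulation of the ring A acetonide ketone with methyl vinyl ketone: Michael addition forms C9–C10, aldol condensation forms C5=C6.
5. Ring A (first ring) comes from 2-methylcyclohexane-1,3-dione: aldol with CH2O (C18), CBS desymmetrisation (fixes C4), hydroxyl-directed reduction (fixes C3), trans-fused acetonide, reoxidation to the C5 ketone, C10 methylation.

Key step: step 11

Remark: locants follow the decalin/side-chain numbering of the target (C17 = CH3 on C8, C18 = CH2O on C4, C19 = CH3 on C4, C20 = CH3 on C10); "syn/anti" refer to C20.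
Assumption: in the oxazaborolidine reduction of 3 the hydroxyl ends cis to the larger CH2OBn group, as is usual for 2-alkyl-2-methylcyclohexane-1,3-diones; therefore this first carbinol only breaks the symmetry (it becomes the C5 ketone) and C3 is set by a directed reduction. Epimers at enolisable centres (C10 in 12, C8 in 18 and 19) are drawn as the equatorial isomers; lactol 32 is an anomer mixture.

**Step 1**
Reactants: 1 2-methylcyclohexane-1,3-dione
Product: 2 2-(hydroxymethyl)-2-methylcyclohexane-1,3-dione
Conditions: 37% aq. CH2O (3 equiv), H2O, 25 °C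
Reagents that add atoms: formaldehyde C=O
Why: Tollens-type aldol (hydroxymethylation) of the enolic β-diketone at its central carbon (future C4) gives C18 by C–C bond formation, because attack through oxygen is reversible, whereas alkoxymethyl chlorides would mainly O-alkylate this dione.

**Step 2**
Reactants: 2 2-(hydroxymethyl)-2-methylcyclohexane-1,3-dione
Product: 3 2-[(benzyloxy)methyl]-2-methylcyclohexane-1,3-dione
Conditions: BnOC(=NH)CCl3, TfOH (cat.), CH2Cl2–cyclohexane, 0 °C to rt
Reagents that add atoms: benzyl 2,2,2-trichloroacetimidate ClC(Cl)(Cl)C(=N)OCc1ccccc1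
Why: Acid-catalysed O-benzylation with the trichloroacetimidate avoids base, which would cause retro-aldol loss of formaldehyde, and makes the C18 arm clearly larger than the methyl group for step 3.

**Step 3**
Reactants: 3 2-[(benzyloxy)methyl]-2-methylcyclohexane-1,3-dione
Product: 4 (2R,3R)-2-[(benzyloxy)methyl]-3-hydroxy-2-methylcyclohexan-1-one (OH cis to CH2OBn)
Conditions: (S)-2-methyl-CBS-oxazaborolidine [(S)-1-methyl-3,3-diphenyltetrahydro-1H,3H-pyrrolo[1,2-c][1,3,2]oxazaborole] (0.2 equiv), BH3·SMe2 (0.6 equiv), THF, −40 °C; MeOH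
Reagents that add atoms: none
Why: Corey–Bakshi–Shibata desymmetrisation: the (S)-catalyst binds a carbonyl anti to its quaternary α-carbon and gives the (R)-carbinol, and of the two enantiotopic carbonyls it reduces the one whose favoured face lies anti to the larger CH2OBn group, so the quaternary carbon (future C4) becomes stereogenic; the carbinol carbon is the future C5.

**Step 4**
Reactants: 4 (2R,3R)-2-[(benzyloxy)methyl]-3-hydroxy-2-methylcyclohexan-1-one
Product: 5 (2R,3R)-2-[(benzyloxy)methyl]-3-[(tert-butyldimethylsilyl)oxy]-2-methylcyclohexan-1-one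
Conditions: TBSOTf, 2,6-lutidine, CH2Cl2, −78 to 0 °C
Reagents that add atoms: tert-butyldimethylsilyl trifluoromethanesulfonate CC(C)(C)[Si](C)(C)OS(=O)(=O)C(F)(F)F
Why: Silylation masks the first carbinol (future C5 ketone) so that only the C18 hydroxyl freed in step 5 can direct the next reduction and enter the acetal.

**Step 5**
Reactants: 5 (2R,3R)-2-[(benzyloxy)methyl]-3-[(tert-butyldimethylsilyl)oxy]-2-methylcyclohexan-1-one
Product: 6 (2R,3R)-3-[(tert-butyldimethylsilyl)oxy]-2-(hydroxymethyl)-2-methylcyclohexan-1-one
Conditions: H2 (1 atm), palladium on carbon (Pd/C), EtOAc, rt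
Reagents that add atoms: none
Why: Hydrogenolysis of the benzyl ether frees the C18 hydroxyl under neutral conditions; the ketone and the silyl ether are inert.

**Step 6**
Reactants: 6 (2R,3R)-3-[(tert-butyldimethylsilyl)oxy]-2-(hydroxymethyl)-2-methylcyclohexan-1-one
Product: 7 (1R,2S,3R)-3-[(tert-butyldimethylsilyl)oxy]-2-(hydroxymethyl)-2-methylcyclohexan-1-ol (free secondary OH trans to CH2OH, cis to CH3)
Conditions: Me4NBH(OAc)3, MeCN–AcOH (1:1), −30 to −20 °C
Reagents that add atoms: none
Why: Saksena–Evans hydroxyl-directed reduction: the C18 alkoxy(acetoxy)borohydride delivers hydride inside a six-membered transition state to the face of the carbonyl that carries C18, so the new C3 hydroxyl is trans to C18 and cis to the C4 methyl, which sets C3.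

**Step 7**
Reactants: 7 (1R,2S,3R)-3-[(tert-butyldimethylsilyl)oxy]-2-(hydroxymethyl)-2-methylcyclohexan-1-ol
Product: 8 5-[(tert-butyldimethylsilyl)oxy]-2,2,4a-trimethylhexahydro-4H-1,3-benzodioxine (trans ring fusion; 4a-CH3 axial; OSi cis to the ring CH2O)
Conditions: Me2C(OMe)2, PPTS (cat.), CH2Cl2, rt
Reagents that add atoms: 2,2-dimethoxypropane COC(C)(C)OC
Why: Acetalisation of the only two free hydroxyls (C3–OH and C18–OH, both equatorial) gives the trans-fused 1,3-dioxane, which locks ring A with the C4 methyl axial.

**Step 8**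
Reactants: 8 5-[(tert-butyldimethylsilyl)oxy]-2,2,4a-trimethylhexahydro-4H-1,3-benzodioxine
Product: 9 2,2,4a-trimethylhexahydro-4H-1,3-benzodioxin-5-ol (trans ring fusion; OH cis to the ring CH2O)
Conditions: Bu4NF, THF, 50 °C
Reagents that add atoms: none
Why: Fluoride cleaves the hindered secondary silyl ether; the acetonide is stable to these conditions.

**Step 9**
Reactants: 9 2,2,4a-trimethylhexahydro-4H-1,3-benzodioxin-5-ol
Product: 10 (4aS,8aR)-2,2,4a-trimethylhexahydro-4H-1,3-benzodioxin-5-one
Conditions: Dess–Martin periodinane, NaHCO3, CH2Cl2, rt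
Reagents that add atoms: none
Why: Dess–Martin oxidation returns the first carbinol to the C5 ketone; C4 is quaternary, so neither epimerisation nor β-elimination can occur.

**Step 10**
Reactants: 10 (4aS,8aR)-2,2,4a-trimethylhexahydro-4H-1,3-benzodioxin-5-one
Product: 12 (4aS,6R,8aR)-2,2,4a,6-tetramethylhexahydro-4H-1,3-benzodioxin-5-one (ring A acetonide ketone with C10 methyl), via lithium enolate 11 (not isolated)
Conditions: LiN(i-Pr)2, THF, −78 °C; MeI, −78 to −20 °C
Reagents that add atoms: iodomethane CI
Why: Enolate alkylation: C4 is quaternary, so the amide base can deprotonate only C10 and MeI gives the C10 methyl ketone (mainly equatorial); this centre is planarised again in step 11.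

**Step 11**
Reactants: 12 ring A acetonide ketone with C10 methyl; 13 methyl vinyl ketone (but-3-en-2-one)
Product: 16 bicyclic 5-en-7-one with C3/C18 acetonide and quaternary C10 (C20 syn to C19), via 1,5-diketone Michael adduct 14 (not isolated), via cis-fused ketol 15 (not isolated)
Conditions: 13 (1.5 equiv), KOt-Bu (0.15 equiv), t-BuOH–THF, 0 °C to rt; then KOH, MeOH, 65 °C
Reagents that add atoms: none
Why: Robinson annulation of a 2,2,6-trisubstituted cyclohexanone: alkoxide forms the only possible enolate of 12 (C5–C10), which adds to 13 in a Michael reaction to form C9–C10 and the quaternary C10 (14). The side-chain methyl ketone then enolises and closes ring B by a 6-(enolendo)-exo-trig aldol addition onto the C5 carbonyl (ketol 15), and E1cB dehydration gives the conjugated 5-en-7-one. The surviving new stereocentre is C10: the trans-fused acetonide holds ring A in the chair with the C4 methyl (C19) axial, so the enone approaches the opposite enolate face and C20 ends syn to C19, the same sense as alkylation of 3-keto decalin enolates anti to an angular methyl. The step needs face selectivity (locked axial C19), a single enolate regiochemistry (quaternary C4) and closure on C5 as the only ring carbonyl. The acetonide is inert to base and no β-elimination is possible because C4 carries no hydrogen; the C5 hydroxyl of 15 is lost, so its configuration does not matter.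

**Step 12**
Reactants: 16 bicyclic 5-en-7-one
Product: 18 8-methyl-5-en-7-one (C8 methyl anti to C20; epimer mixture tolerated), via lithium dienolate 17 (not isolated)
Conditions: LiN(i-Pr)2, THF, −78 °C; MeI, −78 to −20 °C
Reagents that add atoms: iodomethane CI
Why: Kinetic α′-deprotonation of the enone can occur only at C8 (there is no γ-hydrogen, C4 being quaternary) and methylation of the cross-conjugated enolate installs C17; the C8 configuration is lost later.

**Step 13**
Reactants: 18 8-methyl-5-en-7-one
Product: 19 8-methyl trans-decalin-7-one with C3/C18 acetonide (C5–H anti to C20; C8 methyl equatorial)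
Conditions: Li, NH3(l)–THF, t-BuOH (1 equiv), −78 °C; NH4Cl
Reagents that add atoms: none
Why: Dissolving-metal (Birch-type) enone reduction: the β-carbanion at C5 is protonated axially on the face opposite the axial C10 and C4 methyls, which gives the trans ring fusion and sets C5; the C8 methyl settles equatorial on work-up.

**Step 14**
Reactants: 19 8-methyl trans-decalin-7-one
Product: 20 8-methyl-8-en-7-one (trans-decalin; C5–H anti to C20)
Conditions: 2-iodoxybenzoic acid (IBX, 1.5 equiv), DMSO–PhF, 70 °C
Reagents that add atoms: none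
Why: IBX dehydrogenation through the more substituted enol: the methyl substituent and the preference of a trans-fused decalin-7-one to enolise toward C8 both direct the new double bond to C8=C9, giving the α-methyl enone needed for a regiodefined enolate in step 15.

**Step 15**
Reactants: 20 8-methyl-8-en-7-one; 21 tert-butyl(3-iodopropoxy)dimethylsilane
Product: 25 C7 enol triflate (C7=C8) with the 3-(silyloxy)propyl chain on C9 anti to C20, via 3-(silyloxy)propyllithium 22 (not isolated), via lithium dialkylcuprate 23 (not isolated), via lithium enolate 24 (not isolated)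
Conditions: 21, t-BuLi (2 equiv), Et2O, −78 °C; CuBr·SMe2 (0.5 equiv); 20, −78 to −20 °C; PhNTf2, THF, −20 °C to rt
Reagents that add atoms: N-phenylbis(trifluoromethanesulfonimide) O=S(=O)(N(c1ccccc1)S(=O)(=O)C(F)(F)F)C(F)(F)F
Why: Organocuprate 1,4-addition with enolate trapping: the Gilman reagent adds axially at C9 on the face anti to the C10 methyl (as in additions to trans-fused 1-en-3-ones), which sets C9, and the regiospecific C7–C8 enolate is O-sulfonylated so that the later alkene is fixed at C7=C8; the chain brings C11–C13, the three carbons the diene side chain needs between C9 and the alkyne.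

**Step 16**
Reactants: 25 C7 enol triflate
Product: 26 7-ene (C7=C8 with C17 on C8) carrying the C9 3-(silyloxy)propyl chain
Conditions: Pd(OAc)2 (5 mol%), PPh3, HCO2H, n-Bu3N, DMF, 60 °C
Reagents that add atoms: none
Why: Palladium-catalysed formate reduction of an enol triflate: oxidative addition to zerovalent palladium, formate decarboxylation and C–H reductive elimination replace OTf by H without moving the double bond.

**Step 17**
Reactants: 26 7-ene silyl ether
Product: 27 C13 primary alcohol (7-ene; acetonide intact)
Conditions: Bu4NF, THF, rt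
Reagents that add atoms: none
Why: Fluoride cleavage of the primary silyl ether; acetonide and alkene are inert.

**Step 18**
Reactants: 27 C13 primary alcohol
Product: 29 C13 carboxylic acid (7-ene; acetonide intact), via aldehyde 28 (not isolated)
Conditions: TEMPO (2,2,6,6-tetramethylpiperidin-1-oxyl, 0.2 equiv), PhI(OAc)2 (2.5 equiv), MeCN–H2O (1:1), rt
Reagents that add atoms: water O
Why: Nitroxyl-catalysed oxidation of the primary alcohol through the aldehyde and its hydrate to the acid; the trisubstituted alkene and the acetonide tolerate these near-neutral conditions.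

**Step 19**
Reactants: 29 C13 carboxylic acid
Product: 30 iodo δ-lactone (C13–O–C8; C8–O cis to C11; C17 syn to C20; C7–I anti to the lactone oxygen)
Conditions: I2, NaHCO3, MeCN, 0 °C, dark
Reagents that add atoms: iodine II
Why: Iodolactonisation (6-exo, Markovnikov): the carboxylate tethered to C9 opens the iodonium ion at the tertiary carbon C8 and can reach it only on the face of the chain, so C8–O is cis to C11 and C17 ends syn to C20, which sets C8.

**Step 20**
Reactants: 30 iodo δ-lactone
Product: 31 δ-lactone (C8–O cis to C11; acetonide intact)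
Conditions: n-Bu3SnH, AIBN (cat.), toluene, 80 °C
Reagents that add atoms: none
Why: Radical dehalogenation with tin hydride removes the C7 iodine; no stereocentre is touched.

**Step 21**
Reactants: 31 δ-lactone
Product: 32 δ-lactol (anomer mixture)
Conditions: i-Bu2AlH (1.2 equiv), CH2Cl2, −78 °C
Reagents that add atoms: none
Why: Partial reduction of the lactone stops at the tetrahedral aluminium alkoxide at low temperature and gives the lactol on work-up.

**Step 22**
Reactants: 32 δ-lactol
Product: 34 terminal alkyne (C13≡C14) with free C8 tertiary alcohol and intact acetonide, via open-chain hydroxy aldehyde 33 (not isolated)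
Conditions: MeC(O)C(N2)P(O)(OMe)2, K2CO3, MeOH, 0 °C to rt
Reagents that add atoms: dimethyl (1-diazo-2-oxopropyl)phosphonate COP(=O)(OC)C(=[N+]=[N-])C(C)=O
Why: Ohira–Bestmann (Seyferth–Gilbert) homologation: the hydroxy aldehyde in equilibrium with the lactol reacts with the diazomethylphosphonate anion formed by methanolysis, which adds C14 as the alkyne terminus and frees the C8 hydroxyl.

**Step 23**
Reactants: 34 alkyne acetonide
Product: 35 alkyne triol (C3–OH, C8–OH, C18–OH)
Conditions: AcOH–H2O–THF (3:1:1), 45 °C
Reagents that add atoms: none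
Why: Mild acid hydrolysis of the isopropylidene acetal; the tertiary alcohol and the alkyne survive.

**Step 24**
Reactants: 35 alkyne triol
Product: 36 C18 tert-butyldimethylsilyl ether (C3–OH and C8–OH free)
Conditions: TBSCl (1.1 equiv), imidazole, DMF, 0 °C
Reagents that add atoms: tert-butyldimethylsilyl chloride CC(C)(C)[Si](C)(C)Cl
Why: Chemoselective silylation: the primary C18 hydroxyl reacts much faster than the neopentylic secondary C3 and the tertiary C8 hydroxyls, which leaves C3 as the only acylable position.

**Step 25**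
Reactants: 36 C18 silyl ether
Product: 37 C3 acetate C18 silyl ether (C8–OH free)
Conditions: Ac2O, pyridine, DMAP (cat.), CH2Cl2, 0 °C to rt
Reagents that add atoms: acetic anhydride CC(=O)OC(C)=O
Why: DMAP-catalysed acetylation of the secondary C3 alcohol; the hindered tertiary C8 alcohol does not acylate under these conditions.

**Step 26**
Reactants: 37 C3 acetate C18 silyl ether
Product: 38 alkyne with C3 acetate and free C8 and C18 hydroxyls
Conditions: HF·pyridine, THF–pyridine, 0 °C to rt
Reagents that add atoms: none
Why: Acidic fluoride desilylation frees C18–OH without the base-induced O3-to-O18 acetyl migration that Bu4NF could cause.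

**Step 27**
Reactants: 38 alkyne with C3 acetate
Product: 39 CNP0313672.1
Conditions: second-generation Grubbs catalyst RuCl2(=CHPh)(PCy3)(H2IMes) (5 mol%), ethylene (1 atm), CH2Cl2, 40 °C
Reagents that add atoms: ethylene C=C
Why: Ethylene–alkyne cross enyne metathesis: the ruthenium methylidene adds to the terminal alkyne and the vinylcarbene is turned over by ethylene, which gives the 2-substituted buta-1,3-diene (C13=C16 and C14=C15); free hydroxyls and the acetate are tolerated.

**Compound list**
1 | 2-methylcyclohexane-1,3-dione | CC1C(=O)CCCC1=O | starting material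
2 | 2-(hydroxymethyl)-2-methylcyclohexane-1,3-dione | CC1(CO)C(=O)CCCC1=O | intermediate
3 | 2-[(benzyloxy)methyl]-2-methylcyclohexane-1,3-dione | CC1(COCc2ccccc2)C(=O)CCCC1=O | intermediate
4 | (2R,3R)-2-[(benzyloxy)methyl]-3-hydroxy-2-methylcyclohexan-1-one | O=C1CCC[C@@H](O)[C@@]1(C)COCc2ccccc2 | intermediate
5 | (2R,3R)-2-[(benzyloxy)methyl]-3-[(tert-butyldimethylsilyl)oxy]-2-methylcyclohexan-1-one | O=C1CCC[C@@H](O[Si](C)(C)C(C)(C)C)[C@@]1(C)COCc2ccccc2 | intermediate
6 | (2R,3R)-3-[(tert-butyldimethylsilyl)oxy]-2-(hydroxymethyl)-2-methylcyclohexan-1-one | O=C1CCC[C@@H](O[Si](C)(C)C(C)(C)C)[C@@]1(C)CO | intermediate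
7 | (1R,2S,3R)-3-[(tert-butyldimethylsilyl)oxy]-2-(hydroxymethyl)-2-methylcyclohexan-1-ol | O[C@@H]1CCC[C@@H](O[Si](C)(C)C(C)(C)C)[C@@]1(C)CO | intermediate
8 | 5-[(tert-butyldimethylsilyl)oxy]-2,2,4a-trimethylhexahydro-4H-1,3-benzodioxine, trans-fused, OSi cis to ring CH2O | CC(C)(C)[Si](C)(C)O[C@@H]1CCC[C@H]2OC(C)(C)OC[C@]12C | intermediate
9 | 2,2,4a-trimethylhexahydro-4H-1,3-benzodioxin-5-ol, trans-fused, OH cis to ring CH2O | O[C@@H]1CCC[C@H]2OC(C)(C)OC[C@]12C | intermediate
10 | (4aS,8aR)-2,2,4a-trimethylhexahydro-4H-1,3-benzodioxin-5-one | O=C1CCC[C@H]2OC(C)(C)OC[C@]12C | intermediate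
11 | lithium enolate of 10 (C5–C10) | [Li+].[O-]C1=CCC[C@H]2OC(C)(C)OC[C@]12C | intermediate (not isolated)
12 | (4aS,6R,8aR)-2,2,4a,6-tetramethylhexahydro-4H-1,3-benzodioxin-5-one (ring A acetonide ketone with C10 methyl) | C[C@@H]1CC[C@H]2OC(C)(C)OC[C@]2(C)C1=O | intermediate
13 | methyl vinyl ketone (but-3-en-2-one) | C=CC(C)=O | starting material
14 | Michael adduct: 12 carrying a 3-oxobutyl chain on C10 anti to the C4 methyl | CC(=O)CC[C@]1(C)CC[C@H]2OC(C)(C)OC[C@]2(C)C1=O | intermediate (not isolated)
15 | cis-fused ketol: 5-hydroxy-decalin-7-one with C3/C18 acetonide, C5–OH syn to C20 | O=C1CC[C@]2(C)CC[C@H]3OC(C)(C)OC[C@]3(C)[C@]2(O)C1 | intermediate (not isolated)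
16 | bicyclic 5-en-7-one with C3/C18 acetonide and quaternary C10 (C20 syn to C19) | O=C1CC[C@]2(C)CC[C@H]3OC(C)(C)OC[C@]3(C)C2=C1 | intermediate
17 | lithium cross-conjugated dienolate of 16 (C7–O, C7=C8) | [Li+].[O-]C1=CC[C@]2(C)CC[C@H]3OC(C)(C)OC[C@]3(C)C2=C1 | intermediate (not isolated)
18 | 8-methyl-5-en-7-one (C8 methyl anti to C20) | O=C1[C@H](C)C[C@]2(C)CC[C@H]3OC(C)(C)OC[C@]3(C)C2=C1 | intermediate
19 | 8-methyl trans-decalin-7-one with C3/C18 acetonide (C5–H anti to C20, C8 methyl equatorial) | C[C@@H]1C[C@]2(C)CC[C@H]3OC(C)(C)OC[C@]3(C)[C@H]2CC1=O | intermediate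
20 | 8-methyl-8-en-7-one (trans-decalin, C5–H anti to C20) | CC1=C[C@]2(C)CC[C@H]3OC(C)(C)OC[C@]3(C)[C@H]2CC1=O | intermediate
21 | tert-butyl(3-iodopropoxy)dimethylsilane | ICCCO[Si](C)(C)C(C)(C)C | starting material
22 | [3-(tert-butyldimethylsilyloxy)propyl]lithium | [Li]CCCO[Si](C)(C)C(C)(C)C | intermediate (not isolated)
23 | lithium bis[3-(tert-butyldimethylsilyloxy)propyl]cuprate | [Li+].CC(C)(C)[Si](C)(C)OCCC[Cu-]CCCO[Si](C)(C)C(C)(C)C | intermediate (not isolated)
24 | lithium C7–C8 enolate with the C9 chain anti to C20 | [Li+].CC(C)(C)[Si](C)(C)OCCC[C@@H]1[C@]2(C)CC[C@H]3OC(C)(C)OC[C@]3(C)[C@H]2CC([O-])=C1C | intermediate (not isolated)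
25 | C7 enol triflate (C7=C8), C9 3-(silyloxy)propyl chain anti to C20 | CC(C)(C)[Si](C)(C)OCCC[C@@H]1[C@]2(C)CC[C@H]3OC(C)(C)OC[C@]3(C)[C@H]2CC(OS(=O)(=O)C(F)(F)F)=C1C | intermediate
26 | 7-ene with C9 3-(silyloxy)propyl chain | CC(C)(C)[Si](C)(C)OCCC[C@@H]1[C@]2(C)CC[C@H]3OC(C)(C)OC[C@]3(C)[C@H]2CC=C1C | intermediate
27 | C13 primary alcohol (7-ene) | OCCC[C@@H]1[C@]2(C)CC[C@H]3OC(C)(C)OC[C@]3(C)[C@H]2CC=C1C | intermediate
28 | C13 aldehyde (7-ene) | O=CCC[C@@H]1[C@]2(C)CC[C@H]3OC(C)(C)OC[C@]3(C)[C@H]2CC=C1C | intermediate (not isolated)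
29 | C13 carboxylic acid (7-ene) | OC(=O)CC[C@@H]1[C@]2(C)CC[C@H]3OC(C)(C)OC[C@]3(C)[C@H]2CC=C1C | intermediate
30 | iodo δ-lactone (C8–O cis to C11, C7–I anti to O) | O=C1CC[C@@H]2[C@]3(C)CC[C@H]4OC(C)(C)OC[C@]4(C)[C@H]3C[C@@H](I)[C@]2(C)O1 | intermediate
31 | δ-lactone (C8–O cis to C11, C17 syn to C20) | O=C1CC[C@@H]2[C@]3(C)CC[C@H]4OC(C)(C)OC[C@]4(C)[C@H]3CC[C@]2(C)O1 | intermediate
32 | δ-lactol (anomer mixture at C13) | OC1CC[C@@H]2[C@]3(C)CC[C@H]4OC(C)(C)OC[C@]4(C)[C@H]3CC[C@]2(C)O1 | intermediate
33 | open-chain C13 aldehyde with free C8 tertiary alcohol | O=CCC[C@@H]1[C@]2(C)CC[C@H]3OC(C)(C)OC[C@]3(C)[C@H]2CC[C@]1(C)O | intermediate (not isolated)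
34 | terminal alkyne with C8 tertiary alcohol and C3/C18 acetonide | C#CCC[C@@H]1[C@]2(C)CC[C@H]3OC(C)(C)OC[C@]3(C)[C@H]2CC[C@]1(C)O | intermediate
35 | alkyne triol | C#CCC[C@@H]1[C@]2(C)CC[C@@H](O)[C@](C)(CO)[C@H]2CC[C@]1(C)O | intermediate
36 | alkyne diol, C18 tert-butyldimethylsilyl ether | C#CCC[C@@H]1[C@]2(C)CC[C@@H](O)[C@](C)(CO[Si](C)(C)C(C)(C)C)[C@H]2CC[C@]1(C)O | intermediate
37 | alkyne, C3 acetate, C18 silyl ether | C#CCC[C@@H]1[C@]2(C)CC[C@@H](OC(C)=O)[C@](C)(CO[Si](C)(C)C(C)(C)C)[C@H]2CC[C@]1(C)O | intermediate
38 | alkyne, C3 acetate, free C8 and C18 hydroxyls | C#CCC[C@@H]1[C@]2(C)CC[C@@H](OC(C)=O)[C@](C)(CO)[C@H]2CC[C@]1(C)O | intermediate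
39 | CNP0313672.1 | C=CC(=C)CC[C@@H]1[C@]2(C)CC[C@@H](OC(C)=O)[C@](C)(CO)[C@H]2CC[C@]1(C)O | target

Total step count: 27
Longest linear sequence: 27 steps (from 1; 13 and 21 are commercial)

**Steps most likely to fail**

Step 11 (key step). The tetrasubstituted, neopentylic enolate may add too slowly to the vinyl ketone, so that base-induced polymerisation of the acceptor wins. The aldol closure onto the doubly neopentylic C5 carbonyl may also stall at the diketone or ketol stage. Fallback, from 12: irreversible deprotonation with LiN(i-Pr)2 (THF, −78 °C) and Michael addition to 3-(trimethylsilyl)but-3-en-2-one, whose α-silyl group stabilises the adduct enolate and suppresses polymerisation, should give the α-trimethylsilyl 1,5-diketone F1 with the same facial bias. KOH in MeOH at reflux then removes the silyl group and drives the aldol condensation, which comes back to the route at 16.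

Step 15. 1,4-Addition may fail at the neopentylic β-carbon of the α-methyl enone (enone recovered, 1,2-addition or reduction), or O-sulfonylation of the hindered enolate may be incomplete. Fallback, from 20: the smaller and more reactive divinylcuprate (CH2=CHMgBr, CuBr·SMe2, THF, −78 °C) adds at C9 anti to C20, and trapping with PhNTf2 gives the 9-vinyl enol triflate F2. The same Pd(OAc)2/PPh3/HCO2H/n-Bu3N reduction gives the 9-vinyl-7-ene F3. Linear-selective hydroformylation of its monosubstituted alkene (Rh(acac)(CO)2, Xantphos, CO/H2, toluene, 60 °C) adds C13 and comes back to the route at aldehyde 28, here isolated, which Pinnick oxidation (NaClO2, NaH2PO4, 2-methylbut-2-ene) takes to 29.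

Step 19. The carboxylate can reach C8 only on the face of the C9 chain, which needs iodonium formation on the hindered C20 face and a non-diaxial ring opening. Slow cyclisation would allow iodonium reversal or allylic iodination. Fallback, from 26: Mukaiyama hydration (Co(acac)2 cat., PhSiH3, O2, i-PrOH; then PPh3) captures the tertiary C8 radical on the face anti to C20 and gives the C8 tertiary alcohol silyl ether F4. Bu4NF then gives the 8,13-diol F5, and TEMPO/PhI(OAc)2 in CH2Cl2 oxidises the primary alcohol through the lactol to the δ-lactone, which comes back to the route at 31.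

**Further compounds**
F1 | step 11 | α-trimethylsilyl 1,5-diketone (12 with a 3-oxo-2-(trimethylsilyl)butyl chain on C10 anti to the C4 methyl; silyl-bearing carbon as epimer mixture) | CC(=O)C(C[C@]1(C)CC[C@H]2OC(C)(C)OC[C@]2(C)C1=O)[Si](C)(C)C
F2 | step 15 | 9-vinyl C7 enol triflate (vinyl anti to C20) | C=C[C@@H]1[C@]2(C)CC[C@H]3OC(C)(C)OC[C@]3(C)[C@H]2CC(OS(=O)(=O)C(F)(F)F)=C1C
F3 | step 15 | 9-vinyl-7-ene | C=C[C@@H]1[C@]2(C)CC[C@H]3OC(C)(C)OC[C@]3(C)[C@H]2CC=C1C
F4 | step 19 | C8 tertiary alcohol with C9 3-(silyloxy)propyl chain (C8–OH cis to C11) | CC(C)(C)[Si](C)(C)OCCC[C@@H]1[C@]2(C)CC[C@H]3OC(C)(C)OC[C@]3(C)[C@H]2CC[C@]1(C)O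
F5 | step 19 | 8,13-diol | OCCC[C@@H]1[C@]2(C)CC[C@H]3OC(C)(C)OC[C@]3(C)[C@H]2CC[C@]1(C)O
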